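(The earlier runs and the new flask are simulated on assumed constants.)

1. In the alpha run, first end groups and second end groups react to links. With 6.2% of the first end groups left at 5.00 min, the run holds 29.4% links, so I count the links won per first end group consumed, the yield on conversion (the selectivity), 31.3%.

| flask | first end groups | second end groups | remark | time |
|---|---|---|---|---|
| alpha | 0.30 M | 0.30 M | run made earlier |  |
| gamma | 0.30 M | 0.45 M | run made earlier |  |
| birch | 0.30 M | 0.300 M | everything together at the start | 30 min |
| oak | 0.30 M | 0.300 M (fed, over 20 min) | all else is in the flask from the start; the feed brings no volume worth counting | 30 min |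
| alder | 0.30 M (fed, over 20 min) | 0.300 M | all else is in the flask from the start; the feed brings no volume worth counting | 30 min |

| run | time / min | links / % | first end groups / % |
|---|---|---|---|
| alpha | 2.50 | 29.4 | 18.1 |
| alpha | 5.00 | 29.4 | 6.2 |
| alpha | 8.00 | 28.6 | 2.0 |
| alpha | 10.0 | 28.8 | 1.0 |
| alpha | 12.0 | 28.1 | 0.4 |
| alpha | 15.0 | 27.0 | 0.5 |
| alpha | 20.0 | 25.6 | 0.4 |
| gamma | 0.417 | 29.0 | 57.0 |
| gamma | 0.833 | 35.5 | 35.8 |
| gamma | 1.33 | 37.8 | 20.4 |
| gamma | 1.50 | 37.4 | 17.8 |
| gamma | 2.00 | 37.4 | 10.6 |
| gamma | 2.50 | 38.4 | 6.0 |
| gamma | 3.00 | 38.4 | 4.1 |

(each reading ± 0.5 percentage points)

- the analysis behind the earlier runs scatters by 0.5 percentage points, standard deviation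
- a reading or a percentage of links counts all its forms, free or not

- the flask with the highest amount of links, in percent of the first end groups charged ("all alike" if they lie within 1.5 percentage points) (birch / oak / alder / all alike)
- final links, as a percentage of the first end groups charged, in birch
- final links, as a percentage of the first end groups charged, in oak
- final links, as a percentage of the first end groups charged, in alder

2. I read the gamma run, with second end groups at 1.50 times the first, as the curve of links against consumption. Its first reading gives 67.4%, a knee follows, and by 3.00 min it stands at 40.0%.

3. Links stall while first end groups still go, so I take it that a further first end group consumes a link. Making and losing links then both carry first end groups as a factor, and dividing one rate by the other removes that concentration and time.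

4. Alder's feed therefore keeps alpha's path, and I take 31.3% at the end of the feed.

5. Alpha's links then fade by 3.8 percentage points between 5.00 min and 20.0 min. Continuing that line gives 23.1% for birch and 28.8% for alder, which is higher by 5.7 points.

6. In oak, gamma's first reading gives second end groups a half-life of 0.771 min while first end groups stand as charged, far shorter than the feed, so at the start of oak's feed the links form among first end groups in excess. That half-life holds for the start of the feed and lengthens as first end groups fall. I expect oak under 31.3%.

7. The forecast names alder, with 23%, 11% and 24.5% on the ground that “both routes scale with A”; my alder stands above its figure.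

    first end groups + second end groups ⇌ links + by-product (K = 46.5, k = 0.0511 M⁻¹ s⁻¹)
    first end groups + links → side product (k = 0.0421 M⁻¹ s⁻¹)
    crystals ⇌ links, rate k3*(cs3 - [links]) while solid is left; crystals form when [links] > cs3 (solubility = 0.180 M, k = 0.0477 s⁻¹)
    links ⇌ isomer of the product (K = 0.590, k = 0.0138 s⁻¹)

Alder gives 27.7%, birch 24.3% and oak 14.9%, so alder stands highest. At the end of its feed, alder holds 29.6% links with 9.76% of the first end groups left, a yield on conversion of 32.8% against alpha's 31.3%. Oak at that time stands at 15.3%. The flask like alder but with 0.12 M of first end groups has second end groups at 2.50 times the first, and at 30.0 min its yield on conversion is 48.6%.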